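**Strategy**

The plan rests on not brominating ring B but assembling it: its four contiguous carbons C5(Br)–C6(Br)–C1(CH2O)–C2(Br) are supplied by a fully substituted thiophene 1,1-dioxide, and the catechol carbons C3 and C4 by tris(trimethylsilyloxy)ethene. In one operation, cycloaddition, SO2 extrusion and loss of trimethylsilanol form C2–C3 and C4–C5 and deliver the hexasubstituted ring with its catechol already masked as labile silyl ethers. The precursor is the tribromothiophene dioxide already tied through the CH2–O–CH2 bridge to ring A, whose catechol is kept as a diacetate; ring A derives from isovanillin, the heterocycle from 3-methylthiophene.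

Key step: step 9

Remark: the target has no stereocentre. The two transient intermediates of the key step are drawn as one of the two possible orientations of the dienophile across the diene, without endo/exo assignment (racemic); every orientation and face leads to the same achiral arene.

**Route**

Step 1
Reactants: 1 isovanillin (3-hydroxy-4-methoxybenzaldehyde)
Product: 2 2,6-dibromo-3-hydroxy-4-methoxybenzaldehyde
Conditions: Br2 (2.1 equiv), AcOH, rt → 50 °C
Reagents that add atoms: bromine, BrBr
Why: Electrophilic aromatic bromination in which the free C3 hydroxyl, the strongest director, sends bromine to its ortho position C2 and its para position C6, while C5 (activated only by the methoxy group) should stay untouched at two equivalents.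

Step 2
Reactants: 2 2,6-dibromo-3-hydroxy-4-methoxybenzaldehyde
Product: 3 2,6-dibromo-3,4-dihydroxybenzaldehyde
Conditions: BBr3, CH2Cl2, −78 °C → rt; H2O
Reagents that add atoms: none
Why: Lewis-acid cleavage of an aryl methyl ether (BBr3 demethylation) is tolerated by aldehydes and aryl bromides, and it is done here, before any benzylic ether exists that BBr3 could cleave.

Step 3
Reactants: 3 2,6-dibromo-3,4-dihydroxybenzaldehyde
Product: 4 3,4-diacetoxy-2,6-dibromobenzaldehyde
Conditions: Ac2O, pyridine, DMAP (cat.), CH2Cl2, 0 °C → rt
Reagents that add atoms: acetic anhydride, CC(=O)OC(C)=O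
Why: DMAP-catalysed O-acetylation of both phenols; the acetates deactivate ring A towards the later peracid and are removable under very mild conditions at the end.

Step 4
Reactants: 4 3,4-diacetoxy-2,6-dibromobenzaldehyde
Product: 5 3,4-diacetoxy-2,6-dibromobenzyl alcohol
Conditions: BH3·THF, THF, 0 °C; aq. NH4Cl
Reagents that add atoms: none
Why: Chemoselective borane reduction of an aldehyde, which is far faster than reduction of aryl esters and proceeds through a neutral borate, so no alkoxide is present to trigger acetyl migration or loss.

Step 5
Reactants: 6 3-methylthiophene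
Product: 7 2,3,5-tribromo-4-methylthiophene
Conditions: Br2 (3.3 equiv), AcOH, rt → 80 °C
Reagents that add atoms: bromine, BrBr
Why: Exhaustive electrophilic bromination of the electron-rich thiophene substitutes all three ring C–H positions, so no regiochemical question arises.

Step 6
Reactants: 7 2,3,5-tribromo-4-methylthiophene
Product: 8 2,3,5-tribromo-4-(bromomethyl)thiophene
Conditions: NBS (1.05 equiv), AIBN (cat.), PhCF3, reflux
Reagents that add atoms: N-bromosuccinimide, O=C1CCC(=O)N1Br
Why: Wohl–Ziegler radical bromination; the methyl group carries the only C–H bonds in the molecule and gives a stabilised thenyl radical.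

Step 7
Reactants: 5 3,4-diacetoxy-2,6-dibromobenzyl alcohol; 8 2,3,5-tribromo-4-(bromomethyl)thiophene
Product: 9 2,3,5-tribromo-4-[(3,4-diacetoxy-2,6-dibromobenzyloxy)methyl]thiophene
Conditions: Ag2O, 4 Å MS, CH2Cl2, rt, dark
Reagents that add atoms: none
Why: Silver-oxide-mediated Williamson-type etherification of a primary alcohol with a heterobenzylic bromide, in which silver assists halide departure without a strong base, so the aryl acetates should survive.

Step 8
Reactants: 9 2,3,5-tribromo-4-[(3,4-diacetoxy-2,6-dibromobenzyloxy)methyl]thiophene
Product: 10 2,3,5-tribromo-4-[(3,4-diacetoxy-2,6-dibromobenzyloxy)methyl]thiophene 1,1-dioxide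
Conditions: H2O2·urea, (CF3CO)2O, CH2Cl2/MeCN, 0 °C → rt
Reagents that add atoms: trifluoroperacetic acid, OOC(=O)C(F)(F)F (formed in the flask from H2O2·urea and trifluoroacetic anhydride)
Why: Peroxytrifluoroacetic acid oxidation of an electron-poor, fully substituted thiophene to its 1,1-dioxide, as known for tetrahalothiophenes; full substitution suppresses dimerisation of the sulfoxide stage, and the diacetylated, dibrominated ring A and the ether bridge are inert to the electrophilic oxidant.

Step 9
Reactants: 10 2,3,5-tribromo-4-[(3,4-diacetoxy-2,6-dibromobenzyloxy)methyl]thiophene 1,1-dioxide; 11 tris(trimethylsilyloxy)ethene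
Product: 14 3,4-diacetoxy-2,6-dibromobenzyl 2,3,6-tribromo-4,5-bis(trimethylsilyloxy)benzyl ether, via bridged sulfone cycloadduct 12 (not isolated), via tris(silyloxy)cyclohexadiene 13 (not isolated)
Conditions: 11 (3 equiv), PhMe, 60 → 100 °C, Ar, sealed tube; evaporate (no aqueous work-up)
Reagents that add atoms: none
Why: The electron-poor sulfone diene and the electron-rich ketene silyl acetal 11 should combine in an inverse-electron-demand Diels–Alder reaction to the bridged sulfone 12, which extrudes SO2 cheletropically to cyclohexadiene 13; ionisation of an allylic C–OSiMe3 bond at the bis(silyloxy) carbon and loss of the one neighbouring ring proton (net 1,2-elimination of Me3SiOH) then aromatises to 14. The closest known reaction type is the cycloaddition of tetrahalothiophene 1,1-dioxides with alkenes followed by SO2 loss and aromatising elimination, with the elimination paralleling alcohol loss in ketene-acetal cycloadditions of other electron-poor heterodienes. Ring B closes as a six-membered carbocycle by intermolecular (4+2) cycloaddition, the new bonds being C2–C3 and C4–C5 of ring B. No stereocentre remains, since those formed in 12 and 13 are erased on aromatisation. The only selectivity needed is retention of both oxygens, which is secured because the sole ring hydrogen sits on the mono-oxygenated carbon next to the bis(silyloxy) carbon, so either orientation of 11 gives the same arene; the acetates keep ring A out of the reaction.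

Step 10
Reactants: 14 3,4-diacetoxy-2,6-dibromobenzyl 2,3,6-tribromo-4,5-bis(trimethylsilyloxy)benzyl ether
Product: 15 2,6-dibromo-3,4-dihydroxybenzyl 2,3,6-tribromo-4,5-dihydroxybenzyl ether (target)
Conditions: K2CO3 (2 equiv), degassed MeOH/THF, 0 °C, Ar; pH 5 phosphate buffer
Reagents that add atoms: none
Why: Base-mediated methanolysis (transesterification of the aryl acetates and desilylation of the aryl trimethylsilyl ethers) removes the four most labile phenol protecting groups in one cold, brief, oxygen-free operation that should spare the benzylic ether and the catechols.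

**Compound list**

1 | isovanillin (3-hydroxy-4-methoxybenzaldehyde) | COc1ccc(C=O)cc1O | starting material
2 | 2,6-dibromo-3-hydroxy-4-methoxybenzaldehyde | COc1cc(Br)c(C=O)c(Br)c1O | intermediate
3 | 2,6-dibromo-3,4-dihydroxybenzaldehyde | Oc1cc(Br)c(C=O)c(Br)c1O | intermediate
4 | 3,4-diacetoxy-2,6-dibromobenzaldehyde | CC(=O)Oc1cc(Br)c(C=O)c(Br)c1OC(C)=O | intermediate
5 | 3,4-diacetoxy-2,6-dibromobenzyl alcohol | CC(=O)Oc1cc(Br)c(CO)c(Br)c1OC(C)=O | intermediate
6 | 3-methylthiophene | Cc1ccsc1 | starting material
7 | 2,3,5-tribromo-4-methylthiophene | Cc1c(Br)sc(Br)c1Br | intermediate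
8 | 2,3,5-tribromo-4-(bromomethyl)thiophene | BrCc1c(Br)sc(Br)c1Br | intermediate
9 | 2,3,5-tribromo-4-[(3,4-diacetoxy-2,6-dibromobenzyloxy)methyl]thiophene | CC(=O)Oc1cc(Br)c(COCc2c(Br)sc(Br)c2Br)c(Br)c1OC(C)=O | intermediate
10 | 2,3,5-tribromo-4-[(3,4-diacetoxy-2,6-dibromobenzyloxy)methyl]thiophene 1,1-dioxide | CC(=O)Oc1cc(Br)c(COCC2=C(Br)S(=O)(=O)C(Br)=C2Br)c(Br)c1OC(C)=O | intermediate
11 | tris(trimethylsilyloxy)ethene | C[Si](C)(C)OC=C(O[Si](C)(C)C)O[Si](C)(C)C | starting material
12 | 1,2,4-tribromo-3-[(3,4-diacetoxy-2,6-dibromobenzyloxy)methyl]-5,5,6-tris(trimethylsilyloxy)-7-thiabicyclo[2.2.1]hept-2-ene 7,7-dioxide (one orientation drawn, racemic, endo/exo unassigned) | CC(=O)Oc1cc(Br)c(COCC2=C(Br)C3(Br)C(O[Si](C)(C)C)C(O[Si](C)(C)C)(O[Si](C)(C)C)C2(Br)S3(=O)=O)c(Br)c1OC(C)=O | intermediate (not isolated)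
13 | 1,2,4-tribromo-3-[(3,4-diacetoxy-2,6-dibromobenzyloxy)methyl]-5,5,6-tris(trimethylsilyloxy)cyclohexa-1,3-diene (one orientation drawn, racemic) | CC(=O)Oc1cc(Br)c(COCC2=C(Br)C(O[Si](C)(C)C)(O[Si](C)(C)C)C(O[Si](C)(C)C)C(Br)=C2Br)c(Br)c1OC(C)=O | intermediate (not isolated)
14 | 3,4-diacetoxy-2,6-dibromobenzyl 2,3,6-tribromo-4,5-bis(trimethylsilyloxy)benzyl ether | CC(=O)Oc1cc(Br)c(COCc2c(Br)c(O[Si](C)(C)C)c(O[Si](C)(C)C)c(Br)c2Br)c(Br)c1OC(C)=O | intermediate
15 | 2,6-dibromo-3,4-dihydroxybenzyl 2,3,6-tribromo-4,5-dihydroxybenzyl ether | Oc1cc(Br)c(COCc2c(Br)c(O)c(O)c(Br)c2Br)c(Br)c1O | target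

**Step count**

Total steps: 10. Longest linear sequence: 8 steps (steps 1, 2, 3, 4, 7, 8, 9, 10 from isovanillin); the thiophene branch (steps 5 and 6) joins at step 7.

**Steps most likely to fail and fallbacks**

1. Step 9. The ketene silyl acetal may act as a carbon nucleophile and add stepwise to the bromovinyl sulfone (addition–elimination of bromide with silyl transfer) instead of closing the ring, or premature desilylation may divert the diene before it aromatises. The fallback gives up the cycloaddition and takes ring B from a preformed arene, using only known reactions. It sets out from alcohol 5. 4-Methylcatechol (Cc1ccc(O)c(O)c1) would be brominated at its three free positions (Br2, AcOH) to 3,4,6-tribromo-5-methylbenzene-1,2-diol F1, acetylated (Ac2O, pyridine) to 3,4,6-tribromo-5-methyl-1,2-phenylene diacetate F2, and brominated at the methyl group (NBS, AIBN, PhCF3, reflux) to 3,4,6-tribromo-5-(bromomethyl)-1,2-phenylene diacetate F3. Ag2O-mediated etherification of F3 with 5 should give the tetraacetate of the target F4, and cold methanolysis (K2CO3, MeOH, 0 °C) brings the route back at 15.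

2. Step 8. The oxidation may stall at the sulfoxide stage, which can be lost by cycloaddition with itself, or long exposure to the acidic peracid may erode the acetates. The fallback changes the order of events and sets out from bromide 8. This small molecule, free of ether and ester groups, can be treated with excess CF3CO3H at 40 °C to give 2,3,5-tribromo-4-(bromomethyl)thiophene 1,1-dioxide F5. Silver-assisted etherification of this activated allylic bromide with 5 (AgOTf, 2,6-di-tert-butylpyridine, CH2Cl2, 0 °C) comes back to the route at 10.

3. Step 7. Displacement between two doubly ortho-brominated benzylic partners may be slow, so that acetyl transfer from a phenol ester to the benzylic oxygen or hydrolysis of the bromide competes. The fallback forms the ether by reductive etherification instead of substitution and sets out from bromide 8. Hydrolysis (CaCO3, aqueous dioxane, reflux) would give (2,4,5-tribromothiophen-3-yl)methanol F6, and silylation (Me3SiCl, Et3N, CH2Cl2) its trimethylsilyl ether, trimethyl[(2,4,5-tribromothiophen-3-yl)methoxy]silane F7. F7 is then combined with aldehyde 4 and Et3SiH under catalytic Me3SiOTf (CH2Cl2, −78 → 0 °C), which should give ether 9 directly, where it comes back to the route; step 4 is then not needed.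

Further compounds
F1 | step 9 | 3,4,6-tribromo-5-methylbenzene-1,2-diol | Cc1c(Br)c(O)c(O)c(Br)c1Br
F2 | step 9 | 3,4,6-tribromo-5-methyl-1,2-phenylene diacetate | Cc1c(Br)c(OC(C)=O)c(OC(C)=O)c(Br)c1Br
F3 | step 9 | 3,4,6-tribromo-5-(bromomethyl)-1,2-phenylene diacetate | BrCc1c(Br)c(OC(C)=O)c(OC(C)=O)c(Br)c1Br
F4 | step 9 | 3,4-diacetoxy-2,6-dibromobenzyl 4,5-diacetoxy-2,3,6-tribromobenzyl ether | CC(=O)Oc1cc(Br)c(COCc2c(Br)c(OC(C)=O)c(OC(C)=O)c(Br)c2Br)c(Br)c1OC(C)=O
F5 | step 8 | 2,3,5-tribromo-4-(bromomethyl)thiophene 1,1-dioxide | BrCC1=C(Br)S(=O)(=O)C(Br)=C1Br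
F6 | step 7 | (2,4,5-tribromothiophen-3-yl)methanol | OCc1c(Br)sc(Br)c1Br
F7 | step 7 | trimethyl[(2,4,5-tribromothiophen-3-yl)methoxy]silane | C[Si](C)(C)OCc1c(Br)sc(Br)c1Br
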